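in all of them: electrophile 14 mM
- Sunday's: nucleophile 1.05 equiv; the very flask that is asked about, followed so far
- Monday's: nucleophile 0.53 equiv; run made earlier
- flask: nucleophile 1.05 equiv; time 50 min

| Sunday's: time / min | Sunday's: product / % | Monday's: time / min | Monday's: product / % |
|---|---|---|---|
| 5.00 | 16 | 2.00 | 4 |
| 15.0 | 22 | 4.00 | 6 |
| 25.0 | 28 | 5.00 | 10 |
| 40.0 | 29 | 8.00 | 11 |

(each reading ± 2 percentage points)

- product that was removed still counts
- additions bring no volume worth counting

- spring: at 50 min take out 90 % of the product then present, then wait 15 min
- autumn: change nothing and wait 15 min more
- winter: at 50 min add nucleophile, 100 % of the amount charged, then wait 15 min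
- dawn: at 50 min add electrophile, 50.0 % of the amount charged, then wait 15 min

1. product, in percent of the electrophile first charged, at 50 min
2. the remedy with the largest gain of product, or "none" below 2 percentage points (spring / autumn / winter / dawn / none)
3. product present, with what was taken out counted in, in percent of the electrophile first charged, after winter
4. product present, with what was taken out counted in, in percent of the electrophile first charged, after dawn

1. Compare the plateau with the charge. Sunday's flask levels at 28.5 % product, the mean of its readings at 25.0 min and 40.0 min, which is less than the 71.5 % of electrophile still unreacted.

2. Solve the first extreme: the nucleophile never fades. The share of electrophile surviving the first 5.00 min then repeats in every such interval, so Sunday's flask reaches 82.5 % product at 50 min.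

3. Solve the second extreme: the nucleophile stops at the first reading. Sunday's flask then stays at 16 %.

4. Place Sunday's flask between them: its plateau is above the second extreme and below the first. So its nucleophile worked for a while, then went idle. Treat the creep of 1 percentage point between the last readings as a small correction, since it is less than the scatter of 2 points, and drop it. Commit to 28.5 % now.

5. Carry the survival per dose: the share of electrophile that outlives one charge of nucleophile. Assume the nucleophile fades on its own clock. The electrophile then falls pseudo-first-order under it, so equal doses take equal shares, and a number of doses leaves the survival per dose raised to that power. The readings do not prove this assumption.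

6. Apply it. Winter's second dose leaves the square, so product reaches 48.9 %. Sunday stood at 22 % after 15.0 min, below its plateau, so expect winter to end at 48.9 % or some points under it. Dawn's new electrophile meets idle nucleophile, so product stays near 28.5 %. Autumn only waits, and Sunday's creep of 1 point over 15.0 min is below the margin of 2 points, so expect no gain worth counting. Spring takes out product, which this reckoning gives no role, so treat it like autumn. Choose winter.

7. The forecast gives 30 %, winter, 45 % after winter and 38 % after dawn. Its ground: “the reaction has stalled, not run out”. It parts from my reckoning at dawn.

8. The flask gives 28.5 %, winter, 48.7 % after winter and 30.5 % after dawn.

    electrophile + nucleophile → acid set free + product (k = 4.50 M⁻¹ min⁻¹)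
    nucleophile + acid set free ⇌ protonated nucleophile, settled at all times (K = 67000 M⁻¹)
    nucleophile ⇌ dormant form (K = 14.0, k = 0.130 min⁻¹)

The forecast's dawn stands 7.5 points above the flask. At 50.0 min the flask held free nucleophile at 1.98 % of its charge, with 3.79 mM protonated nucleophile and 6.63 mM dormant form. Squaring the survival per dose gave 48.9 % for winter, and the flask gave 48.7 %. Now take the neighbour charged with 4.20 equiv of nucleophile: that is 4.00 doses, so the reckoning gives 73.9 % product at 50.0 min. That neighbour holds 81.4 % product, with 19 % of its electrophile left.

All runs were computed with made-up constants; scatter was added.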